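**Retrosynthetic overview**
- The aryl ether C–O bond is cut last: Mitsunobu union of isofraxidin with a (2S,3R,5R)-2-(hydroxymethyl)oxolan-3-ol.
- The oxolane ring is opened to an epoxy diol; in the forward sense the C5 hydroxyl opens a terminal epoxide 5-exo with inversion.
- The epoxy diol comes from a 1,3-anti diol, made by hydroxyl-directed reduction of a β-hydroxy enone.
- Key C–C bond: a chelation-controlled Mukaiyama aldol between (3R)-3,4-bis(benzyloxy)butan-2-one (from methyl (R)-glycerate acetonide) and the silyl dienol ether of mesityl oxide; it delivers the whole C10 side chain.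
- Ring order: the coumarin pyranone ring is closed first (separate branch from syringaldehyde), the oxolane second; the final union forms no ring.

Assumption: LiN(i-Pr)2, i-PrMgCl and MeMgBr are used as purchased solutions.

**Step 1**
Reactants: 1 methyl (4R)-2,2-dimethyl-1,3-dioxolane-4-carboxylate
Product: 2 methyl (2R)-2,3-dihydroxypropanoate
Conditions: TsOH·H2O (5 mol%), MeOH, rt
Reagents that add atoms: none
Why: Acid-catalysed transacetalisation (acetonide methanolysis) frees the diol without touching the ester or the α-stereocentre, which is not enolised under mild acid.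

**Step 2**
Reactants: 2 methyl (2R)-2,3-dihydroxypropanoate
Product: 3 methyl (2R)-2,3-bis(benzyloxy)propanoate
Conditions: BnOC(=NH)CCl3 (2.6 equiv), CF3SO3H (5 mol%), cyclohexane/CH2Cl2 2:1, 0 °C to rt
Reagents that add atoms: benzyl 2,2,2-trichloroacetimidate, ClC(Cl)(Cl)C(=N)OCc1ccccc1
Why: Acid-catalysed O-benzylation with a trichloroacetimidate alkylates both hydroxyls without base, so the α-alkoxy ester neither racemises nor β-eliminates.

**Step 3**
Reactants: 3 methyl (2R)-2,3-bis(benzyloxy)propanoate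
Product: 4 (2R)-2,3-bis(benzyloxy)-N-methoxy-N-methylpropanamide
Conditions: MeNH(OMe)·HCl, i-PrMgCl, THF, −20 to 0 °C
Reagents that add atoms: N,O-dimethylhydroxylamine hydrochloride, CNOC.Cl
Why: Weinreb amide formation by aminolysis of the ester with the chloromagnesium amide is fast at low temperature and leaves the benzyl ethers and the α-stereocentre intact.

**Step 4**
Reactants: 4 (2R)-2,3-bis(benzyloxy)-N-methoxy-N-methylpropanamide
Product: 5 (3R)-3,4-bis(benzyloxy)butan-2-one
Conditions: MeMgBr, THF, −10 °C; aq NH4Cl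
Reagents that add atoms: methylmagnesium bromide, C[Mg]Br
Why: Weinreb ketone synthesis: the chelated tetrahedral magnesium adduct survives until work-up, so MeMgBr adds only once and the α-benzyloxy stereocentre is kept.

**Step 5**
Reactants: 6 4-methylpent-3-en-2-one (mesityl oxide)
Product: 8 trimethyl[(4-methylpenta-1,3-dien-2-yl)oxy]silane, via lithium dienolate 7 (not isolated)
Conditions: LiN(i-Pr)2, THF, −78 °C; then Me3SiCl, −78 °C to rt
Reagents that add atoms: chlorotrimethylsilane, C[Si](C)(C)Cl
Why: Kinetic deprotonation of the enone at its acetyl methyl by the hindered amide base, then O-silylation, gives the cross-conjugated 2-silyloxy diene (silyl enol ether formation).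

**Step 6**
Reactants: 5 (3R)-3,4-bis(benzyloxy)butan-2-one; 8 trimethyl[(4-methylpenta-1,3-dien-2-yl)oxy]silane
Product: 9 (6R,7R)-7,8-bis(benzyloxy)-6-hydroxy-2,6-dimethyloct-2-en-4-one
Conditions: TiCl4 (1.1 equiv), CH2Cl2, −78 °C (5 premixed 10 min), then 8 (1.5 equiv), −78 °C, 2 h; pH 7 buffer
Reagents that add atoms: none
Why: Chelation-controlled Mukaiyama aldol addition: TiCl4 ties the ketone C=O and the α-benzyloxy oxygen of 5 into a five-membered Cram chelate, and the terminal CH2 of 8 attacks the face opposite the CH2OBn arm, setting the tertiary carbinol as 6R, while the benzyl ethers tolerate TiCl4 at −78 °C.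

**Step 7**
Reactants: 9 (6R,7R)-7,8-bis(benzyloxy)-6-hydroxy-2,6-dimethyloct-2-en-4-one
Product: 10 (4R,6R,7R)-7,8-bis(benzyloxy)-2,6-dimethyloct-2-ene-4,6-diol
Conditions: Me4NBH(OAc)3 (5 equiv), MeCN/AcOH 1:1, −30 °C
Reagents that add atoms: none
Why: Evans–Saksena hydroxyl-directed reduction: the tertiary alcohol binds boron and delivers hydride intramolecularly through a chair with the bulky C7 branch equatorial, giving the 1,3-anti diol (new 4R centre) by clean 1,2-reduction of the enone.

**Step 8**
Reactants: 10 (4R,6R,7R)-7,8-bis(benzyloxy)-2,6-dimethyloct-2-ene-4,6-diol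
Product: 11 (2R,3R,5R)-3,7-dimethyloct-6-ene-1,2,3,5-tetrol
Conditions: Li (6 equiv), NH3(l)/THF, −78 °C, 20 min; solid NH4Cl
Reagents that add atoms: none
Why: Dissolving-metal (Birch-type) debenzylation cleaves both benzyl ethers, while the isolated trisubstituted alkene and the lithium alkoxides, the allylic one included, are not reduced and no stereocentre is touched.

**Step 9**
Reactants: 11 (2R,3R,5R)-3,7-dimethyloct-6-ene-1,2,3,5-tetrol
Product: 12 (2R,3R,5R)-2,3,5-trihydroxy-3,7-dimethyloct-6-en-1-yl 4-methylbenzenesulfonate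
Conditions: TsCl (1.05 equiv), Bu2SnO (2 mol%), Et3N, CH2Cl2, 0 °C to rt
Reagents that add atoms: 4-methylbenzenesulfonyl chloride, Cc1ccc(cc1)S(Cl)(=O)=O
Why: Dibutylstannylene-catalysed regioselective sulfonylation activates the terminal 1,2-diol so that only the primary hydroxyl is tosylated, leaving the secondary, allylic and tertiary hydroxyls free.

**Step 10**
Reactants: 12 (2R,3R,5R)-2,3,5-trihydroxy-3,7-dimethyloct-6-en-1-yl 4-methylbenzenesulfonate
Product: 14 (2S,3R,5R)-2-(hydroxymethyl)-3-methyl-5-(2-methylprop-1-en-1-yl)oxolan-3-ol, via epoxy diol 13 (not isolated)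
Conditions: K2CO3, MeOH, 0 °C; then (+)-camphor-10-sulfonic acid (10 mol%), CH2Cl2, 0 °C
Reagents that add atoms: none
Why: Intramolecular Williamson etherification onto the primary tosylate gives the terminal epoxide with its CH stereocentre untouched, and acid-catalysed 5-exo-tet epoxide opening by the allylic hydroxyl with inversion at that CH then sets the 2S ring carbon and, with the preset 3R and 5R centres, the 2,5-trans oxolane.

**Step 11**
Reactants: 15 4-hydroxy-3,5-dimethoxybenzaldehyde (syringaldehyde)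
Product: 16 2-bromo-4-hydroxy-3,5-dimethoxybenzaldehyde
Conditions: Br2 (1.0 equiv), NaOAc, AcOH, rt
Reagents that add atoms: bromine, BrBr
Why: Electrophilic aromatic bromination occurs at the only free ring positions, which are equivalent and activated ortho and para by the two methoxy groups, so one equivalent of bromine gives a single monobromide.

**Step 12**
Reactants: 16 2-bromo-4-hydroxy-3,5-dimethoxybenzaldehyde
Product: 17 2,4-dihydroxy-3,5-dimethoxybenzaldehyde
Conditions: NaOH (aq), Cu powder (cat.), reflux, N2; then HCl to pH 2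
Reagents that add atoms: sodium hydroxide, [Na+].[OH-]
Why: Copper-catalysed Ullmann-type hydroxylation replaces the bromide ortho to the formyl group by hydroxide, the aldehyde being shielded from Cannizzaro reaction as its electron-rich phenoxide.

**Step 13**
Reactants: 17 2,4-dihydroxy-3,5-dimethoxybenzaldehyde
Product: 19 7-hydroxy-6,8-dimethoxy-2H-chromen-2-one (isofraxidin), via cinnamate ester 18 (not isolated)
Conditions: Ph3P=CHCO2Et, PhNEt2, reflux (about 215 °C)
Reagents that add atoms: ethyl (triphenylphosphoranylidene)acetate, CCOC(=O)C=P(c1ccccc1)(c1ccccc1)c1ccccc1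
Why: Wittig olefination of the salicylaldehyde gives the cinnamate, which at this temperature isomerises from E to Z and lactonises with loss of ethanol to the coumarin, the free phenols being tolerated by the stabilised ylide.

**Step 14**
Reactants: 14 (2S,3R,5R)-2-(hydroxymethyl)-3-methyl-5-(2-methylprop-1-en-1-yl)oxolan-3-ol; 19 7-hydroxy-6,8-dimethoxy-2H-chromen-2-one
Product: 20 7-{[(2S,3R,5R)-3-hydroxy-3-methyl-5-(2-methylprop-1-en-1-yl)oxolan-2-yl]methoxy}-6,8-dimethoxy-2H-chromen-2-one
Conditions: PPh3, diisopropyl azodicarboxylate, THF, 0 °C to rt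
Reagents that add atoms: none
Why: Mitsunobu etherification: the acidic coumarin phenol displaces the activated primary alcohol at a non-stereogenic carbon, while the tertiary alcohol cannot be activated and the lactone and alkene are inert.

**Compound list**
1 | methyl (4R)-2,2-dimethyl-1,3-dioxolane-4-carboxylate | COC(=O)[C@H]1COC(C)(C)O1 | starting material
2 | methyl (2R)-2,3-dihydroxypropanoate | COC(=O)[C@H](O)CO | intermediate
3 | methyl (2R)-2,3-bis(benzyloxy)propanoate | COC(=O)[C@H](OCc1ccccc1)COCc1ccccc1 | intermediate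
4 | (2R)-2,3-bis(benzyloxy)-N-methoxy-N-methylpropanamide | CON(C)C(=O)[C@H](OCc1ccccc1)COCc1ccccc1 | intermediate
5 | (3R)-3,4-bis(benzyloxy)butan-2-one | CC(=O)[C@H](OCc1ccccc1)COCc1ccccc1 | intermediate
6 | 4-methylpent-3-en-2-one (mesityl oxide) | CC(C)=CC(C)=O | starting material
7 | lithium 4-methylpenta-1,3-dien-2-olate | [Li+].[O-]C(=C)C=C(C)C | intermediate
8 | trimethyl[(4-methylpenta-1,3-dien-2-yl)oxy]silane | CC(C)=CC(=C)O[Si](C)(C)C | intermediate
9 | (6R,7R)-7,8-bis(benzyloxy)-6-hydroxy-2,6-dimethyloct-2-en-4-one | CC(C)=CC(=O)C[C@@](C)(O)[C@H](OCc1ccccc1)COCc1ccccc1 | intermediate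
10 | (4R,6R,7R)-7,8-bis(benzyloxy)-2,6-dimethyloct-2-ene-4,6-diol | CC(C)=C[C@H](O)C[C@@](C)(O)[C@H](OCc1ccccc1)COCc1ccccc1 | intermediate
11 | (2R,3R,5R)-3,7-dimethyloct-6-ene-1,2,3,5-tetrol | CC(C)=C[C@H](O)C[C@@](C)(O)[C@H](O)CO | intermediate
12 | (2R,3R,5R)-2,3,5-trihydroxy-3,7-dimethyloct-6-en-1-yl 4-methylbenzenesulfonate | CC(C)=C[C@H](O)C[C@@](C)(O)[C@H](O)COS(=O)(=O)c1ccc(C)cc1 | intermediate
13 | (2R,4R)-6-methyl-2-[(2R)-oxiran-2-yl]hept-5-ene-2,4-diol | CC(C)=C[C@H](O)C[C@@](C)(O)[C@H]1CO1 | intermediate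
14 | (2S,3R,5R)-2-(hydroxymethyl)-3-methyl-5-(2-methylprop-1-en-1-yl)oxolan-3-ol | CC(C)=C[C@H]1C[C@@](C)(O)[C@H](CO)O1 | intermediate
15 | 4-hydroxy-3,5-dimethoxybenzaldehyde (syringaldehyde) | COc1cc(C=O)cc(OC)c1O | starting material
16 | 2-bromo-4-hydroxy-3,5-dimethoxybenzaldehyde | COc1cc(C=O)c(Br)c(OC)c1O | intermediate
17 | 2,4-dihydroxy-3,5-dimethoxybenzaldehyde | COc1cc(C=O)c(O)c(OC)c1O | intermediate
18 | ethyl (2E)-3-(2,4-dihydroxy-3,5-dimethoxyphenyl)prop-2-enoate | CCOC(=O)/C=C/c1cc(OC)c(O)c(OC)c1O | intermediate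
19 | 7-hydroxy-6,8-dimethoxy-2H-chromen-2-one (isofraxidin) | COc1cc2ccc(=O)oc2c(OC)c1O | intermediate
20 | 7-{[(2S,3R,5R)-3-hydroxy-3-methyl-5-(2-methylprop-1-en-1-yl)oxolan-2-yl]methoxy}-6,8-dimethoxy-2H-chromen-2-one | COc1cc2ccc(=O)oc2c(OC)c1OC[C@@H]1O[C@@H](C=C(C)C)C[C@@]1(C)O | target

**Step count and risks**
Total step count: 14. Longest linear sequence: 10 steps (steps 1, 2, 3, 4, 6, 7, 8, 9, 10, 14, from compound 1).

Step 6 is the most likely to fail. The acceptor is a ketone, the tertiary aldol can revert or dehydrate on the Lewis acid, and the facial control depends entirely on the α-chelate. The fallback sets out from 5 and attacks the same chelate with a simpler nucleophile whose adduct cannot revert. Allyltrimethylsilane with TiCl4 in CH2Cl2 at −78 °C (chelation-controlled carbonyl allylation) gives (2R,3R)-1,2-bis(benzyloxy)-3-methylhex-5-en-3-ol F1. Ozonolysis (O3, CH2Cl2/MeOH, −78 °C, then PPh3) gives (3R,4R)-4,5-bis(benzyloxy)-3-hydroxy-3-methylpentanal F2. Addition of 2-methylprop-1-enylmagnesium bromide (THF, −78 °C) gives 7,8-bis(benzyloxy)-2,6-dimethyloct-2-ene-4,6-diol as a mixture of C4 epimers F3. Oxidation of the allylic alcohol with MnO2 in CH2Cl2 gives the enone, and the route is rejoined at 9.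

Step 7 is the second risk. The directing carbinol is tertiary, so the chair must carry an axial methyl and the anti selectivity may be only moderate. The fallback sets out from 9 and replaces substrate control by reagent control. Silylation with Et3SiOSO2CF3 and 2,6-lutidine gives (6R,7R)-7,8-bis(benzyloxy)-2,6-dimethyl-6-[(triethylsilyl)oxy]oct-2-en-4-one F4. Oxazaborolidine-catalysed reduction with (S)-1-methyl-3,3-diphenyltetrahydro-1H,3H-pyrrolo[1,2-c][1,3,2]oxazaborole (20 mol%) and catecholborane in toluene at −78 °C, where the alkenyl group acts as the large substituent, gives (4R,6R,7R)-7,8-bis(benzyloxy)-2,6-dimethyl-6-[(triethylsilyl)oxy]oct-2-en-4-ol F5. Bu4NF in THF removes the silyl group, and the route is rejoined at 10.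

Step 14 is the third risk. The phenol of 19 is flanked by two methoxy groups and the primary alcohol of 14 is β-branched, so the Mitsunobu coupling may stall. The fallback sets out from 14 and makes the side chain the isolated electrophile. TsCl in pyridine at 0 °C sulfonylates only the primary hydroxyl and gives [(2S,3R,5R)-3-hydroxy-3-methyl-5-(2-methylprop-1-en-1-yl)oxolan-2-yl]methyl 4-methylbenzenesulfonate F6. Alkylation of 19 with F6 (Cs2CO3, DMF, 60 °C; the trans tertiary alkoxide cannot close an oxetane) gives the ether, and the route is rejoined at 20.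

**Further compounds**
F1 | step 6 | (2R,3R)-1,2-bis(benzyloxy)-3-methylhex-5-en-3-ol | C=CC[C@@](C)(O)[C@H](OCc1ccccc1)COCc1ccccc1
F2 | step 6 | (3R,4R)-4,5-bis(benzyloxy)-3-hydroxy-3-methylpentanal | O=CC[C@@](C)(O)[C@H](OCc1ccccc1)COCc1ccccc1
F3 | step 6 | (6R,7R)-7,8-bis(benzyloxy)-2,6-dimethyloct-2-ene-4,6-diol (C4 epimer mixture) | CC(C)=CC(O)C[C@@](C)(O)[C@H](OCc1ccccc1)COCc1ccccc1
F4 | step 7 | (6R,7R)-7,8-bis(benzyloxy)-2,6-dimethyl-6-[(triethylsilyl)oxy]oct-2-en-4-one | CC(C)=CC(=O)C[C@@](C)(O[Si](CC)(CC)CC)[C@H](OCc1ccccc1)COCc1ccccc1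
F5 | step 7 | (4R,6R,7R)-7,8-bis(benzyloxy)-2,6-dimethyl-6-[(triethylsilyl)oxy]oct-2-en-4-ol | CC(C)=C[C@H](O)C[C@@](C)(O[Si](CC)(CC)CC)[C@H](OCc1ccccc1)COCc1ccccc1
F6 | step 14 | [(2S,3R,5R)-3-hydroxy-3-methyl-5-(2-methylprop-1-en-1-yl)oxolan-2-yl]methyl 4-methylbenzenesulfonate | Cc1ccc(cc1)S(=O)(=O)OC[C@@H]1O[C@@H](C=C(C)C)C[C@@]1(C)O
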